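**Strategy.** The cyclobutane is disconnected across C1'–C2' and C3'–C4', so that the adjacent fully substituted carbons C1' (oxygen, aryl) and C4' (two methyls) derive from a tetrasubstituted enol ether without alkene geometry. One dichloroketene [2+2] cycloaddition closes the four-membered ring, forms both bonds and sets C1', the only stereocentre, under control of a 1-(2,4,6-triisopropylphenyl)ethyl ether. The precursor is the enol ether ArC(OR*)=CMe2 with Ar = 2,5-dimethoxyphenyl. The C2' chlorines are kept until the auxiliary has been removed by acid, because they suppress ionisation at C1'; the arene is turned into the naphthazarin last, by oxidation to the quinone and a furan Diels–Alder annulation.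

Key step: step 3

Locants: C1' carries oxygen and the aryl group, C2' and C3' are the ring CH2 carbons of the target, C4' carries the two methyls.

Assumption: enol ether 6 is taken to react with the auxiliary O–C bond anti to C=C and its carbinol C–H in the alkene plane, so that the ketene adds anti to the triisopropylphenyl ring; on this model the (S)-alcohol gives the required (R)-C1', and the (R)-alcohol would be used in step 1 if the sense proved opposite.

Step 1
Reactants: 1 2,5-dimethoxybenzoyl chloride; 2 (1S)-1-(2,4,6-triisopropylphenyl)ethan-1-ol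
Product: 4 (1S)-1-(2,4,6-triisopropylphenyl)ethyl 2,5-dimethoxybenzoate, via lithium alkoxide 3 (not isolated)
Conditions: n-BuLi, THF, −78 °C; then 1, −78 → 25 °C
Reagents that add atoms: none
Why: Nucleophilic acyl substitution (O-acylation of a preformed lithium alkoxide by an aroyl chloride) esterifies the hindered benzylic alcohol under basic, non-ionising conditions, so the auxiliary stereocentre is untouched.

Step 2
Reactants: 4 (1S)-1-(2,4,6-triisopropylphenyl)ethyl 2,5-dimethoxybenzoate; 5 2,2-dibromopropane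
Product: 6 1,4-dimethoxy-2-{2-methyl-1-[(1S)-1-(2,4,6-triisopropylphenyl)ethoxy]prop-1-en-1-yl}benzene
Conditions: TiCl4, Zn, TMEDA, PbCl2 (cat.), THF, 25 °C; Et3N-buffered work-up
Reagents that add atoms: none
Why: Takai–Utimoto alkylidenation of an ester: the titanium isopropylidene species made from 5, Zn and TiCl4 turns C=O into C=CMe2 through an oxatitanacyclobutane, and because both new alkene substituents are methyl no geometry has to be controlled.

Step 3
Reactants: 6 1,4-dimethoxy-2-{2-methyl-1-[(1S)-1-(2,4,6-triisopropylphenyl)ethoxy]prop-1-en-1-yl}benzene; 7 trichloroacetyl chloride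
Product: 9 (3S)-2,2-dichloro-3-(2,5-dimethoxyphenyl)-4,4-dimethyl-3-[(1S)-1-(2,4,6-triisopropylphenyl)ethoxy]cyclobutan-1-one, via dichloroketene 8 (not isolated)
Conditions: Zn–Cu couple, Et2O–DME, 0 → 25 °C, slow addition of 7; cold NaHCO3 (aq) work-up
Reagents that add atoms: none
Why: Ketene–enol ether [2+2] cycloaddition with dichloroketene made in the flask by zinc dechlorination of 7: the nucleophilic Me2C carbon of 6 attacks the ketene carbonyl carbon (C4'–C3' bond) to give an oxocarbenium/dichloroenolate zwitterion stabilised by the aryl group and the ether oxygen. The four-membered ring is closed by collapse of this zwitterion, the CCl2 enolate carbon bonding to C1' (C1'–C2' bond; stepwise polar closure, an intramolecular C-alkylation of the enolate). The closest known reactions are the facially selective dichloroketene cycloadditions of enol ethers of 1-(2,4,6-triisopropylphenyl)ethanol and the dichloroketene cycloadditions of α-aryl silyl enol ethers. C1' is set by the auxiliary: with its carbinol C–H in the alkene plane the triisopropylphenyl ring covers one π-face and the ketene arrives from the other. The regiochemistry (carbonyl at C3' next to CMe2, CCl2 at C2') follows from the polarisation of the enol ether, and since C4' carries two methyls no E/Z question arises. DME binds the ZnCl2 formed, which would otherwise reopen the donor–acceptor cyclobutanone.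

Step 4
Reactants: 9 (3S)-2,2-dichloro-3-(2,5-dimethoxyphenyl)-4,4-dimethyl-3-[(1S)-1-(2,4,6-triisopropylphenyl)ethoxy]cyclobutan-1-one
Product: 10 (3R)-2,2-dichloro-3-(2,5-dimethoxyphenyl)-4,4-dimethyl-3-[(1S)-1-(2,4,6-triisopropylphenyl)ethoxy]cyclobutan-1-ol as both C1 epimers (C3 unchanged in space; only the descriptor changes)
Conditions: NaBH4, MeOH–THF, −40 → 0 °C
Reagents that add atoms: none
Why: Borohydride reduction of the strained, electron-poor cyclobutanone removes the acceptor carbonyl before any acid is used, so that the alkoxy-aryl-substituted ring can no longer open by retro-aldol-type fragmentation; the new carbinol centre needs no control because step 7 deletes it.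

Step 5
Reactants: 10 (3R)-2,2-dichloro-3-(2,5-dimethoxyphenyl)-4,4-dimethyl-3-[(1S)-1-(2,4,6-triisopropylphenyl)ethoxy]cyclobutan-1-ol
Product: 11 O-[(3R)-2,2-dichloro-3-(2,5-dimethoxyphenyl)-4,4-dimethyl-3-[(1S)-1-(2,4,6-triisopropylphenyl)ethoxy]cyclobutyl] O-phenyl carbonothioate
Conditions: PhOC(S)Cl, pyridine, DMAP (cat.), CH2Cl2, 0 → 25 °C
Reagents that add atoms: O-phenyl chlorothionoformate, S=C(Cl)Oc1ccccc1
Why: DMAP-catalysed thioacylation of the secondary alcohol gives the Barton–McCombie precursor under weakly basic conditions that avoid alkoxide-driven ring contraction of the chlorohydrin.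

Step 6
Reactants: 11 O-[(3R)-2,2-dichloro-3-(2,5-dimethoxyphenyl)-4,4-dimethyl-3-[(1S)-1-(2,4,6-triisopropylphenyl)ethoxy]cyclobutyl] O-phenyl carbonothioate
Product: 12 O-[(3R)-2,2-dichloro-3-(2,5-dimethoxyphenyl)-3-hydroxy-4,4-dimethylcyclobutyl] O-phenyl carbonothioate
Conditions: CF3CO2H, CH2Cl2, 0 → 25 °C
Reagents that add atoms: none
Why: Acidolysis of the benzylic auxiliary ether (SN1/E1 at the auxiliary carbon, the cation leaving as the styrene) is chemoselective because ionisation of the other C–O bond, at C1', is shut down by the two chlorines on the neighbouring C2', so C1' keeps its configuration.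

Step 7
Reactants: 12 O-[(3R)-2,2-dichloro-3-(2,5-dimethoxyphenyl)-3-hydroxy-4,4-dimethylcyclobutyl] O-phenyl carbonothioate
Product: 13 (1R)-1-(2,5-dimethoxyphenyl)-2,2-dimethylcyclobutan-1-ol
Conditions: Bu3SnH (excess), AIBN, toluene, 110 °C
Reagents that add atoms: none
Why: Tin hydride radical chain reduction combines Barton–McCombie deoxygenation at C3' with stepwise hydrodechlorination at C2'; no radical is formed at C1', and hydrogen transfer from excess stannane should outrun β-chlorine loss or cyclobutyl ring opening.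

Step 8
Reactants: 13 (1R)-1-(2,5-dimethoxyphenyl)-2,2-dimethylcyclobutan-1-ol; 14 angelic anhydride [(2Z)-2-methylbut-2-enoic anhydride]
Product: 16 (1R)-1-(2,5-dimethoxyphenyl)-2,2-dimethylcyclobutyl (2Z)-2-methylbut-2-enoate, via lithium cyclobutanolate 15 (not isolated)
Conditions: LiN(SiMe3)2, THF, −78 °C; then 14, −78 → 25 °C
Reagents that add atoms: none
Why: O-Acylation of the lithium alkoxide by angelic anhydride is a stereoconservative angeloylation, since no nucleophilic catalyst or amine is present to isomerise the (Z)-enoate to the tiglate and the alkoxide is reactive enough for the congested tertiary centre.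

Step 9
Reactants: 16 (1R)-1-(2,5-dimethoxyphenyl)-2,2-dimethylcyclobutyl (2Z)-2-methylbut-2-enoate
Product: 17 (1R)-1-(3,6-dioxocyclohexa-1,4-dien-1-yl)-2,2-dimethylcyclobutyl (2Z)-2-methylbut-2-enoate
Conditions: (NH4)2Ce(NO3)6, MeCN–H2O, 0 °C, short reaction time
Reagents that add atoms: water, O
Why: Oxidative demethylation of the 1,4-dimethoxyarene with (NH4)2Ce(NO3)6 gives the p-benzoquinone (the quinone oxygens come from water) and leaves the ester and the quaternary C1' alone.

Step 10
Reactants: 17 (1R)-1-(3,6-dioxocyclohexa-1,4-dien-1-yl)-2,2-dimethylcyclobutyl (2Z)-2-methylbut-2-enoate; 18 2,5-bis(trimethylsilyloxy)furan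
Product: 20 (1R)-1-(5,8-dihydroxy-1,4-dioxo-1,4-dihydronaphthalen-2-yl)-2,2-dimethylcyclobutyl (2Z)-2-methylbut-2-enoate (the target), via oxygen-bridged cycloadduct 19 (not isolated)
Conditions: CH2Cl2, −78 → 25 °C; then dilute HCl (aq), THF, 25 °C
Reagents that add atoms: none
Why: Diels–Alder cycloaddition of the electron-rich furan 18 to the unsubstituted C5=C6 bond of quinone 17 (the other quinone alkene is blocked by the quaternary substituent), then acid-promoted opening of the oxygen bridge with loss of the silyl groups, should give a tetraketone that enolises to the aromatic naphthazarin without touching C1'.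

**Compound list**

1 | 2,5-dimethoxybenzoyl chloride | COc1ccc(OC)c(C(=O)Cl)c1 | starting material
2 | (1S)-1-(2,4,6-triisopropylphenyl)ethan-1-ol | C[C@H](O)c1c(C(C)C)cc(C(C)C)cc1C(C)C | starting material
3 | lithium (1S)-1-(2,4,6-triisopropylphenyl)ethan-1-olate | [Li+].C[C@H]([O-])c1c(C(C)C)cc(C(C)C)cc1C(C)C | intermediate
4 | (1S)-1-(2,4,6-triisopropylphenyl)ethyl 2,5-dimethoxybenzoate | COc1ccc(OC)c(C(=O)O[C@@H](C)c2c(C(C)C)cc(C(C)C)cc2C(C)C)c1 | intermediate
5 | 2,2-dibromopropane | CC(C)(Br)Br | starting material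
6 | 1,4-dimethoxy-2-{2-methyl-1-[(1S)-1-(2,4,6-triisopropylphenyl)ethoxy]prop-1-en-1-yl}benzene | CC(C)=C(O[C@@H](C)c1c(C(C)C)cc(C(C)C)cc1C(C)C)c1cc(OC)ccc1OC | intermediate
7 | trichloroacetyl chloride | ClC(Cl)(Cl)C(Cl)=O | starting material
8 | dichloroketene | ClC(Cl)=C=O | intermediate
9 | (3S)-2,2-dichloro-3-(2,5-dimethoxyphenyl)-4,4-dimethyl-3-[(1S)-1-(2,4,6-triisopropylphenyl)ethoxy]cyclobutan-1-one | O=C1C(Cl)(Cl)[C@](O[C@@H](C)c2c(C(C)C)cc(C(C)C)cc2C(C)C)(c2cc(OC)ccc2OC)C1(C)C | intermediate
10 | (3R)-2,2-dichloro-3-(2,5-dimethoxyphenyl)-4,4-dimethyl-3-[(1S)-1-(2,4,6-triisopropylphenyl)ethoxy]cyclobutan-1-ol, C1 epimers | OC1C(Cl)(Cl)[C@](O[C@@H](C)c2c(C(C)C)cc(C(C)C)cc2C(C)C)(c2cc(OC)ccc2OC)C1(C)C | intermediate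
11 | O-[(3R)-2,2-dichloro-3-(2,5-dimethoxyphenyl)-4,4-dimethyl-3-[(1S)-1-(2,4,6-triisopropylphenyl)ethoxy]cyclobutyl] O-phenyl carbonothioate | S=C(Oc1ccccc1)OC1C(Cl)(Cl)[C@](O[C@@H](C)c2c(C(C)C)cc(C(C)C)cc2C(C)C)(c2cc(OC)ccc2OC)C1(C)C | intermediate
12 | O-[(3R)-2,2-dichloro-3-(2,5-dimethoxyphenyl)-3-hydroxy-4,4-dimethylcyclobutyl] O-phenyl carbonothioate | S=C(Oc1ccccc1)OC1C(Cl)(Cl)[C@](O)(c2cc(OC)ccc2OC)C1(C)C | intermediate
13 | (1R)-1-(2,5-dimethoxyphenyl)-2,2-dimethylcyclobutan-1-ol | O[C@]1(c2cc(OC)ccc2OC)CCC1(C)C | intermediate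
14 | angelic anhydride, (2Z)-2-methylbut-2-enoic anhydride | C/C=C(/C)C(=O)OC(=O)/C(C)=C\C | starting material
15 | lithium (1R)-1-(2,5-dimethoxyphenyl)-2,2-dimethylcyclobutan-1-olate | [Li+].[O-][C@]1(c2cc(OC)ccc2OC)CCC1(C)C | intermediate
16 | (1R)-1-(2,5-dimethoxyphenyl)-2,2-dimethylcyclobutyl (2Z)-2-methylbut-2-enoate | C/C=C(/C)C(=O)O[C@]1(c2cc(OC)ccc2OC)CCC1(C)C | intermediate
17 | (1R)-1-(3,6-dioxocyclohexa-1,4-dien-1-yl)-2,2-dimethylcyclobutyl (2Z)-2-methylbut-2-enoate | C/C=C(/C)C(=O)O[C@]1(C2=CC(=O)C=CC2=O)CCC1(C)C | intermediate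
18 | 2,5-bis(trimethylsilyloxy)furan | C[Si](C)(C)Oc1ccc(O[Si](C)(C)C)o1 | starting material
19 | Diels–Alder adduct: 5,8-epoxy-4a,5,8,8a-tetrahydronaphthalene-1,4-dione with OSiMe3 at C5 and C8 and the (1R)-1-angeloyloxy-2,2-dimethylcyclobutyl group at C2 (adduct diastereomers) | C/C=C(/C)C(=O)O[C@]1(C2=CC(=O)C3C(C2=O)C4(O[Si](C)(C)C)C=CC3(O[Si](C)(C)C)O4)CCC1(C)C | intermediate
20 | (1R)-1-(5,8-dihydroxy-1,4-dioxo-1,4-dihydronaphthalen-2-yl)-2,2-dimethylcyclobutyl (2Z)-2-methylbut-2-enoate | C/C=C(/C)C(=O)O[C@]1(C2=CC(=O)c3c(O)ccc(O)c3C2=O)CCC1(C)C | target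

**Step count.** 10 steps in total; the longest linear sequence is 10 steps (2 → 20).

**Steps most likely to fail**

1. Step 3 (key step). The π-facial discrimination may be insufficient at a tetrasubstituted α-aryl enol ether. The zwitterion may also fail to close at the congested C1', losing the auxiliary cation or closing on oxygen instead. The fallback gives up the auxiliary and uses no numbered compound. It sets out from purchased 2-bromo-1,4-dimethoxybenzene F1, which undergoes bromine–lithium exchange (n-BuLi, THF, −78 °C) to (2,5-dimethoxyphenyl)lithium F2. This adds to purchased 2,2-dimethylcyclobutan-1-one F3 to give racemic 1-(2,5-dimethoxyphenyl)-2,2-dimethylcyclobutan-1-ol F4. Preparative chromatography on a chiral stationary phase separates the enantiomers, and the (R)-alcohol is 13, where the route is rejoined for steps 8 to 10.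

2. Step 2. The titanium isopropylidene species may decompose by β-hydride loss faster than it adds to the shielded ester carbonyl, so that conversion stays low. The fallback forms the aryl–alkene bond instead of the C=C bond and sets out from 2. Acylation with 2-methylpropanoyl chloride F5 (pyridine, DMAP cat., CH2Cl2) gives (1S)-1-(2,4,6-triisopropylphenyl)ethyl 2-methylpropanoate F6. KN(SiMe3)2 (THF–DMPU, −78 °C) gives the potassium enolate F7, which is trapped on oxygen with (PhO)2P(O)Cl as the ketene acetal phosphate F8. Suzuki–Miyaura coupling of F8 with (2,5-dimethoxyphenyl)boronic acid F9 (Pd(OAc)2, SPhos, K3PO4, dioxane–H2O) gives 6, where the route is rejoined.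

3. Step 7. The radical chain may stall at the monochloride because chlorine abstraction from the hindered secondary C2'–Cl bond is slow, or the C2' radical next to the aryl-bearing carbon may rearrange. The fallback removes the chlorines by two-electron reduction while they are still α to the ketone and sets out from 9.
   - Zn–Cu couple and NH4Cl in MeOH give the dechlorinated ketone F10; NaBH4 gives the cyclobutanol F11; PhOC(S)Cl, pyridine and DMAP give its O-phenyl thionocarbonate F12.
   - Bu3SnH/AIBN then only has to carry out the Barton–McCombie deoxygenation, giving the auxiliary ether F13.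
   - Because C1' is now unprotected against ionisation, the arene is oxidised first with (NH4)2Ce(NO3)6 to the quinone ether F14, whose electron-poor ring disfavours a C1' cation.
   - CF3CO2H removes the auxiliary to give the hydroxy quinone F15. Na2S2O4 reduces it to the hydroquinone F16, which is methylated in the same flask (Me2SO4, KOH, Bu4NBr) to 13, where the route is rejoined.

**Further compounds**

F1 | step 3 | 2-bromo-1,4-dimethoxybenzene (purchased) | COc1ccc(OC)c(Br)c1
F2 | step 3 | (2,5-dimethoxyphenyl)lithium | [Li]c1cc(OC)ccc1OC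
F3 | step 3 | 2,2-dimethylcyclobutan-1-one (purchased) | CC1(C)CCC1=O
F4 | step 3 | racemic 1-(2,5-dimethoxyphenyl)-2,2-dimethylcyclobutan-1-ol | OC1(c2cc(OC)ccc2OC)CCC1(C)C
F5 | step 2 | 2-methylpropanoyl chloride (purchased) | CC(C)C(Cl)=O
F6 | step 2 | (1S)-1-(2,4,6-triisopropylphenyl)ethyl 2-methylpropanoate | CC(C)C(=O)O[C@@H](C)c1c(C(C)C)cc(C(C)C)cc1C(C)C
F7 | step 2 | potassium 2-methyl-1-[(1S)-1-(2,4,6-triisopropylphenyl)ethoxy]prop-1-en-1-olate | [K+].CC(C)=C([O-])O[C@@H](C)c1c(C(C)C)cc(C(C)C)cc1C(C)C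
F8 | step 2 | 2-methyl-1-[(1S)-1-(2,4,6-triisopropylphenyl)ethoxy]prop-1-en-1-yl diphenyl phosphate | CC(C)=C(O[C@@H](C)c1c(C(C)C)cc(C(C)C)cc1C(C)C)OP(=O)(Oc1ccccc1)Oc1ccccc1
F9 | step 2 | (2,5-dimethoxyphenyl)boronic acid (purchased) | COc1ccc(OC)c(B(O)O)c1
F10 | step 7 | (3S)-3-(2,5-dimethoxyphenyl)-2,2-dimethyl-3-[(1S)-1-(2,4,6-triisopropylphenyl)ethoxy]cyclobutan-1-one | O=C1C[C@](O[C@@H](C)c2c(C(C)C)cc(C(C)C)cc2C(C)C)(c2cc(OC)ccc2OC)C1(C)C
F11 | step 7 | (3R)-3-(2,5-dimethoxyphenyl)-2,2-dimethyl-3-[(1S)-1-(2,4,6-triisopropylphenyl)ethoxy]cyclobutan-1-ol, C1 epimers | OC1C[C@](O[C@@H](C)c2c(C(C)C)cc(C(C)C)cc2C(C)C)(c2cc(OC)ccc2OC)C1(C)C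
F12 | step 7 | O-[(3R)-3-(2,5-dimethoxyphenyl)-2,2-dimethyl-3-[(1S)-1-(2,4,6-triisopropylphenyl)ethoxy]cyclobutyl] O-phenyl carbonothioate | S=C(Oc1ccccc1)OC1C[C@](O[C@@H](C)c2c(C(C)C)cc(C(C)C)cc2C(C)C)(c2cc(OC)ccc2OC)C1(C)C
F13 | step 7 | 2-{(1R)-2,2-dimethyl-1-[(1S)-1-(2,4,6-triisopropylphenyl)ethoxy]cyclobutyl}-1,4-dimethoxybenzene | C1C[C@](O[C@@H](C)c2c(C(C)C)cc(C(C)C)cc2C(C)C)(c2cc(OC)ccc2OC)C1(C)C
F14 | step 7 | 2-{(1R)-2,2-dimethyl-1-[(1S)-1-(2,4,6-triisopropylphenyl)ethoxy]cyclobutyl}cyclohexa-2,5-diene-1,4-dione | C1C[C@](O[C@@H](C)c2c(C(C)C)cc(C(C)C)cc2C(C)C)(C2=CC(=O)C=CC2=O)C1(C)C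
F15 | step 7 | 2-[(1R)-1-hydroxy-2,2-dimethylcyclobutyl]cyclohexa-2,5-diene-1,4-dione | O[C@]1(C2=CC(=O)C=CC2=O)CCC1(C)C
F16 | step 7 | 2-[(1R)-1-hydroxy-2,2-dimethylcyclobutyl]benzene-1,4-diol | O[C@]1(c2cc(O)ccc2O)CCC1(C)C
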